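The earlier runs and the new flask come from a simulation for substances that don't exist, noise included.

The first reading of this flask, at 15.0 min, already had intermediate A on its way down, to 9.5 % by the next reading, so the thing to watch lies in the minutes before it.

- spring: substrate 1.1 M; reagent 0.77 M; the very flask that is asked about, followed so far
- flask: substrate 1.1 M; reagent 0.770 M; time 12 h

spring run (percent of the substrate charged)

| time / min | intermediate A / % | target / % |
|---|---|---|
| 15.0 | 14.6 | 6.1 |
| 30.0 | 9.5 | 10.6 |
| 50.0 | 4.3 | 13.3 |
| 60.0 | 4.7 | 15.0 |
| 80.0 | 2.6 | 14.6 |

(readings scatter by 1 percentage point)



1. the best time, 12 h at the latest, for intermediate A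
2. the amount of intermediate A, in percent of the substrate charged, at that time
3. earliest time at which at least nineteen twentieths of that best amount are there
4. latest time at which they still are

One thing looked wrong. Reagent was charged at 70.0 % of the substrate, yet intermediate A plus target averaged 19.1 % over the readings, far less than that charge, and the sum did not climb from first reading to last. I read this flat sum as substrate leaving early by another way. The reading came to 4.25: this is the lost-per-kept, a selectivity factor, the substrate found in neither column for each unit found in the two. So I expected a top for intermediate A below 19.1 %, and before the first reading.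

The forecast put the top at 19 % at 0.1 h, with the band from 0.065 h to 0.16 h. It said: “The maximum therefore lies before the first reading.”

The flask gave 15.9 % at 0.140 h, later than forecast. The band ran from 0.0911 h to 0.210 h, and it closed before the first reading.

    substrate + reagent ⇌ intermediate A (K = 2.20 L mol⁻¹, k = 0.00160 L mol⁻¹ s⁻¹)
    reagent + intermediate A → intermediate B (k = 3.70 × 10⁻⁴ L mol⁻¹ s⁻¹)
    intermediate B ⇌ intermediate C (K = 1.70, k = 8.90 × 10⁻⁴ s⁻¹)
    reagent + intermediate A → target (k = 0.00110 L mol⁻¹ s⁻¹)
    intermediate C → side product (k = 0.0130 s⁻¹)
    2 substrate → homo dimer (k = 0.00150 L mol⁻¹ s⁻¹)

At 12.0 h this flask held 19.9 % of target and 0.0404 % of intermediate A, a lost-per-kept of 4.01, with 73.2 % standing as homo dimer. The scheme sets homo dimer, which takes two substrate, against the step of substrate with reagent, so I scaled the lost-per-kept from the readings by c(substrate) at fixed c(reagent), a rough scaling, as the lost also hold side product. For the neighbour flask, charged with 0.28 M of substrate, this gave 1.08, hence a kept share of 48.1 %. At 12.0 h the neighbour flask held 16.3 % of side product and 48.3 % of target.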